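The runs come from a simulation for an exercise; scatter was added.

The amounts come first. The reagent in the second phase, charged per litre of the first phase, is 0.0900 M in eta and 1.10 M in gamma, and I had to decide which recipe to charge next for a clean target.

| flask | substrate | reagent in the second phase | remark | time | volume of the second phase over the first |
|---|---|---|---|---|---|
| ash | 0.29 M | 1.1 equiv | run made earlier |  |  |
| cedar | 1.4 M | 1.1 equiv | run made earlier |  |  |
| maple | 1 M | 0.80 equiv | run made earlier |  |  |
| gamma | 1.0 M | 1.10 equiv |  | 12 min | 1.0 |
| alpha | 0.60 M | 0.360 equiv |  | 12 min | 1.0 |
| eta | 0.25 M | 0.360 equiv |  | 12 min | 1.0 |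
| zeta | 0.30 M | 0.740 equiv |  | 12 min | 1.0 |

| run | time / min | target / % | over-reacted product / % |
|---|---|---|---|
| ash | 0.833 | 1 | 0 |
| ash | 2.00 | 4 | 0 |
| ash | 4.00 | 8 | 0 |
| ash | 6.00 | 11 | 3 |
| cedar | 0.833 | 0 | 0 |
| cedar | 2.00 | 9 | 2 |
| cedar | 4.00 | 19 | 5 |
| cedar | 6.00 | 30 | 6 |
| maple | 1.50 | 6 | 0 |
| maple | 3.00 | 7 | 0 |
| maple | 5.00 | 14 | 2 |
| maple | 6.00 | 19 | 2 |

(standard deviation of a reading: 2 percentage points)

1. the flasks by share of target in all that became target or over-reacted product or side product, highest first, at 12 min (gamma / alpha / eta / zeta)
2. the share of target in all that became target or over-reacted product or side product of the flask you put first, at 12 min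
3. the share of target in all that became target or over-reacted product or side product of the flask you put last, at 12 min

- in percentages every species weighs as the substrate in it: one side product counts as two
- in the second phase: reagent in the second phase; everything else is in the first
- charges count per volume of the first phase; a concentration in a rate is the amount of a species over the volume of its own phase; every rate counts per litre of the first phase
- on the list of suspects stand: reagent in the reaction phase <-> reagent in the second phase; substrate + reagent in the reaction phase -> target; reagent in the reaction phase + target -> over-reacted product; substrate + target -> side product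
- the earlier runs hold the two phases in the same ratio of volumes as the flask asked about

The suspects place over-reacted product downstream of target. I assumed that, at low conversion and a fixed volume ratio, target grows as the reagent charged times the time, a quantity I call the dose, and over-reacted product as the square of the dose. Their ratio should then rise in proportion to the dose. So I carried the over-reaction ratio, over-reacted product per target, read at cedar's last reading as 0.200 and scaled by dose. That reading carries a scatter of 2 percentage points on 6%, about a third of its value. Maple's dose gives 0.104, and maple read 0.105, on 2% of over-reacted product with the same scatter. Ash's dose gives 0.0414, but ash read 0.273, on 3% with the same scatter, so these readings did not prove the scaling.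

At 12 min my ratios were 0.0234 for eta, 0.0561 for alpha, 0.0577 for zeta and 0.286 for gamma. Alpha and zeta could not be told apart at this scatter. The runs hold no reading of side product, so my shares of target (the selectivity) counted over-reacted product by itself: 97.7% for eta and 77.8% for gamma. I chose eta as the recipe to charge.

The forecast gave eta > zeta > alpha > gamma, with 96% for the first flask and 74% for the last, each lower than my share for that flask . Of the middle places it said: “Alpha and zeta are otherwise tied, so I place zeta ahead”.

The flask gave eta > zeta > alpha > gamma, with 93.5% and 69.8%.

    reagent in the reaction phase ⇌ reagent in the second phase, rate k1*([reagent in the reaction phase] - [reagent in the second phase]/K1) per volume of the first phase (partition coefficient = 0.320, kL = 0.00140 s⁻¹)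
    substrate + reagent in the reaction phase → target (k = 0.00210 L mol⁻¹ s⁻¹)
    reagent in the reaction phase + target → over-reacted product (k = 0.00150 L mol⁻¹ s⁻¹)
    substrate + target → side product (k = 2.90 × 10⁻⁴ L mol⁻¹ s⁻¹)

Gamma at 12 min held a ratio of 0.273 against my 0.286. A neighbour of gamma, charged with 0.40 M of substrate at the same equivalents, has a dose that gives a ratio of 0.114 and a share of 89.8% when side product is not counted. At 12 min that neighbour held 23.3% target and 2.91% over-reacted product, a ratio of 0.125. It also held 1.54% side product, and its share of target was 83.9%.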